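(The constants belong to no real substance; the result is computed.)

In a one-step world, with G going first-order to a single product, the percentage made would not see the charge; this flask has one step that does.

    G → D (k1 = 0.033 s⁻¹)
    G → E (k2 = 0.0054 s⁻¹)
    E ⇌ X (K3 = 0.44, k3 = 0.015 s⁻¹)
    X → L (k4 = 0.011 s⁻¹)
    X → J (k5 = 0.049 s⁻¹)
    D → X (k6 = 0.017 s⁻¹)
    G + E → G.E (k7 = 0.14 L mol⁻¹ s⁻¹)

| setting | alder | birch | oak | cedar |
|---|---|---|---|---|
| G | 0.012 M | 0.030 M | 0.10 M | 0.30 M |
| time | 10 min | 10 min | 10 min | 10 min |

1. amount of J at the end, in percent of the G charged for alder, birch, oak, cedar, in this order
2. how the row runs (falls all the way / hardly changes / rises all the way / falls, then rises / rises, then falls)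

- a species is counted by the G in it: one G.E counts as two
- "hardly changes" means that all values lie within two and a half points (for a concentration: within two and a half percent of the largest)
- run time (alder): 10 min

Without step 7, G leaves at 0.0384 s⁻¹, and what reaches X splits towards J with a share (selectivity) of 81.7%. Step 7 locks two G in G.E per event, so we want to know how much E the falling G meets.

We start at the low end, and we need not integrate. Weighting each pool by the G still present turns every rate balance into algebra, with each pool carrying an extra loss equal to G's own. Solving the balances of D, X and E, with X falling back at 0.0341 s⁻¹, gives 0.162 as the E met per G. The factors of two, from the square of G and from the two G per event, cancel. In alder this gives 0.707%, the trap number: step 7's constant times the charge times the E met per G, over G's own loss. It reads directly as the share of the charge ending in G.E, as long as it is small.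

At the high end, suppose each E is caught as it appears. E then comes at 0.0174 s⁻¹ per G, counting D as if it passed at once, which overstates. Two G per catch give a ceiling of 62.3%. We join the ends as share = number / (1 + number / ceiling), and J is the split of what remains, counted for a fully drained flask.

| Flask | Trap number | Share in G.E | J |
|---|---|---|---|
| alder | 0.707% | 0.699% | 81.1% |
| birch | 1.77% | 1.72% | 80.3% |
| oak | 5.89% | 5.38% | 77.3% |
| cedar | 17.7% | 13.8% | 70.4% |

One number serves for alder and birch; in cedar the ceiling already matters. Since the share in G.E grows from each flask to the next, our row reads: falls all the way.

The forecast gave 80.6%, 79.8%, 76.8% and 70%, lower than ours at each point, and falls all the way, saying that “the yield falls steadily as the charge rises”.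

The simulation gives 80.6%, 79.8%, 77.1% and 71.3%: falls all the way.

Scaled by the charge, the alder trap number becomes 17.7% for cedar, more than the 12.2% of G.E read there. In alder, X has a half-life of 0.24 min by step 5 against 1.1 min by step 4, shorter by a factor of 4.45, and at 10.0 min alder holds 80.6% as J beside 18.1% as L.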